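The constants to watch are the dissolution coefficient 0.41 s⁻¹, the solubility 0.23 mM, and the two loss constants 0.069 s⁻¹ and 0.029 s⁻¹, which turn dissolved target into over-reaction product and decomposed product.

starting material 20 mM; reagent in the second phase 1.05 equiv; time 4.0 min; volume of the second phase over the first 0.25

- Tuesday's: doubling the transfer coefficient of step 2, all else as stated
- Wednesday's: doubling the dissolution coefficient of step 1, all else as stated
- Monday's: doubling the transfer coefficient of step 6, all else as stated
- Friday's: doubling the amount of reagent in the second phase, all else as stated

1. the target and product in the second phase and crystals together standing at 4.0 min, as a percentage of the starting material charged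
2. the change that raises the amount of target and product in the second phase and crystals together at 4.0 min, in percent of the starting material charged most ("none" if none brings more than 2 percentage points) (Tuesday's / Wednesday's / Monday's / Friday's / none)
3. amount of target and product in the second phase and crystals together at 4.0 min, in percent of the starting material charged, after Friday's

- target is meant together with its product in the second phase and crystals
- in the second phase: reagent in the second phase, product in the second phase; everything else is in the first
- charges count per volume of the first phase; a concentration in a rate is the amount of a species over the volume of its own phase; every rate counts per litre of the first phase
- solid, in amounts per volume of the solution: crystals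
- run time (flask): 4.0 min

How soon is the reagent in play? It crosses into the reaction phase with a time constant of 18.0 s, short against the 4.0 min of the run. So I take the charge of starting material, the limiting reagent at 1.05 equiv, as turned into target early.

Where does that target go? The solubility is 1.15% of the charge, so a saturated solution holds hardly any of it, and target made beyond that either forms crystals or is lost to over-reaction product and decomposed product.

What can be frozen? Write dissolution as a steady stream out of the crystals, coefficient times solubility, minus a return proportional to dissolved target. The dissolved pool then has a single time constant, 1.97 s, short against the run. It stores little, and whatever enters leaves by a fixed split: a share 19.3% is lost, and the rest goes to crystals.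

And what enters? The charge once, plus the crystal stream, 0.283 min⁻¹ as a fraction of the charge. Multiplying stream by share gives the crystal drain, 0.0546 min⁻¹, the fraction of the charge lost each minute while crystals stand. The crystals are the target's resting state.

So the rule: one minus the share, minus drain times time, which gives 58.9%.

The weak spot? The rule holds while crystals stand, and 58.9% at the end leaves plenty.

And the changes? Neither the reagent charge nor a transfer coefficient appears in the share or the drain, so I expect Tuesday's, Monday's and Friday's to leave 58.9% in place. Wednesday's raises the drain but cuts the share to 10.7%, giving 65.2%, a gain of 6.3 percentage points.

The forecast gave 59.1% (from 57.5% to 60.5%), Wednesday's as best and 59.1% after Friday's, holding that “This integral does not depend on how fast the target forms”.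

    crystals ⇌ target, rate k1*(cs1 - [target]) while solid is left; crystals form when [target] > cs1 (cs1 = 0.23 mM, k1 = 0.41 s⁻¹)
    target ⇌ product in the second phase, rate k2*([target] - [product in the second phase]/K2) per volume of the first phase (K2 = 1.1, k2 = 0.11 s⁻¹)
    starting material + reagent in the reaction phase → target (k3 = 120 L mol⁻¹ s⁻¹)
    target → over-reaction product (k4 = 0.069 s⁻¹)
    target → decomposed product (k5 = 0.029 s⁻¹)
    reagent in the reaction phase ⇌ reagent in the second phase, rate k6*([reagent in the reaction phase] - [reagent in the second phase]/K6) per volume of the first phase (K6 = 3.6, k6 = 0.050 s⁻¹)

The simulation gives 59.1%, with Wednesday's best at 6.2 points and 59.1% after Friday's. In this flask crystals stood at 68.8% of the charge at 2.00 min and 58.0% at 4.00 min, while the drain over that span comes to 10.9%. In the neighbour flask with 8.0 mM of starting material, same equivalents and same time, the stream stays but the charge shrinks, so the drain becomes 0.136 min⁻¹ and the rule gives 26.3%; that flask, with crystals at 23.9%, holds 26.9%.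

The numbers of this flask stand for no real mixture; the run is a simulation.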